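The interflavan C4–C6 bond is made last but one, by Friedel–Crafts union of flavan-3,4-diol 8 with benzylated ent-epifisetinidol 16. Everything rests on building ring C of the upper unit in one operation from the titanium phenolate of 3-(benzyloxy)phenol and an enantiopure trans-epoxy aldehyde: the phenolate adds through its ortho carbon to the aldehyde (C4–C4a), and its oxygen then opens the oxirane at the benzylic carbon, closing the pyran ring through O1–C2 with inversion. The step exploits ring A as an ortho C,O-dinucleophile and the para-oxygenated benzylic C2 next to ring B. The same annulation with the enantiomeric epoxide starts the lower unit.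

Key step: step 4

Remark: the target is read as guibourtinidol-(4α→6)-ent-epifisetinidol, upper unit (2R,3S,4R) and lower unit (2S,3S). C4 of diols 8 and 13 forms as an epimer mixture and is drawn without configuration because it is erased later.

Step 1
Reactants: 1 4-(benzyloxy)benzaldehyde; 2 (triphenylphosphoranylidene)acetaldehyde
Product: 3 (E)-3-[4-(benzyloxy)phenyl]prop-2-enal
Conditions: toluene, 80 °C
Reagents that add atoms: none
Why: Wittig olefination with the stabilised formyl ylide adds reversibly and should give the (E)-enal; no stereocenter is formed.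

Step 2
Reactants: 3 (E)-3-[4-(benzyloxy)phenyl]prop-2-enal
Product: 4 (2R,3S)-3-[4-(benzyloxy)phenyl]oxirane-2-carbaldehyde
Conditions: 35% aq. H2O2 (1.3 equiv), (R)-2-{bis[3,5-bis(trifluoromethyl)phenyl](trimethylsilyloxy)methyl}pyrrolidine (10 mol%), CH2Cl2, rt
Reagents that add atoms: hydrogen peroxide, OO
Why: Organocatalytic iminium–enamine epoxidation of an enal, in which hydroperoxide adds to the beta carbon on the face left open by the silyloxydiarylmethyl group of the (R)-catalyst and the enamine closes the oxirane, which should set both centers as the trans-(2R,3S) epoxide.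

Step 3
Reactants: 5 3-(benzyloxy)phenol
Product: 6 [3-(benzyloxy)phenoxy]titanium triisopropoxide
Conditions: Ti(OiPr)4 (1.0 equiv), toluene, rt; i-PrOH stripped with toluene under reduced pressure; residue kept under argon as a CH2Cl2 stock solution (one batch serves steps 4 and 7)
Reagents that add atoms: titanium tetraisopropoxide, CC(C)O[Ti](OC(C)C)(OC(C)C)OC(C)C
Why: Alcoholysis of a titanium alkoxide by the more acidic phenol (ligand exchange), driven to the aryloxide by removal of propan-2-ol; no stereocenter is formed.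

Step 4
Reactants: 4 (2R,3S)-3-[4-(benzyloxy)phenyl]oxirane-2-carbaldehyde; 6 [3-(benzyloxy)phenoxy]titanium triisopropoxide
Product: 8 (2R,3S)-7-(benzyloxy)-2-[4-(benzyloxy)phenyl]chromane-3,4-diol (2,3-trans; C4 epimers), via titanium-bound epoxy carbinol 7 (not isolated)
Conditions: 6 (1.1 equiv, CH2Cl2 stock solution), 4, CH2Cl2, −20 °C to rt; aq. potassium sodium tartrate
Reagents that add atoms: none
Why: Proposed new method: the aryloxytitanium species 6 binds the aldehyde of 4 and adds through its free ortho carbon (para to the benzyloxy group) in a six-membered chelate, forming C4–C4a and leaving carbinol 7 on the metal; the closest known reaction type is the ortho-selective hydroxyalkylation of magnesium and titanium phenolates by aldehydes. The titanium alkoxide then activates the oxirane oxygen as in the Ti(OiPr)4-mediated distal opening of 2,3-epoxy alcohols, and the phenolate oxygen attacks the benzylic oxirane carbon, forming O1–C2. This closes pyran ring C in the 6-endo-tet mode. C2 is set by inversion at the benzylic carbon and C3 is carried over from the oxirane, so the trans-(2R,3S) oxirane should give the 2,3-trans (2R,3S) flavan, while C4 arises uncontrolled and is erased in step 11. The step needs ortho over para attack on the phenol, secured by the metal template, and 6-endo over 5-exo opening, secured by the para-benzyloxyphenyl group that stabilises developing positive charge at C2 and by the chelate that holds the epoxy alkoxide.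

Step 5
Reactants: 9 3,4-bis(benzyloxy)benzaldehyde; 2 (triphenylphosphoranylidene)acetaldehyde
Product: 10 (E)-3-[3,4-bis(benzyloxy)phenyl]prop-2-enal
Conditions: toluene, 80 °C
Reagents that add atoms: none
Why: Wittig olefination with the stabilised formyl ylide should give the (E)-enal; no stereocenter is formed.

Step 6
Reactants: 10 (E)-3-[3,4-bis(benzyloxy)phenyl]prop-2-enal
Product: 11 (2S,3R)-3-[3,4-bis(benzyloxy)phenyl]oxirane-2-carbaldehyde
Conditions: 35% aq. H2O2 (1.3 equiv), (S)-2-{bis[3,5-bis(trifluoromethyl)phenyl](trimethylsilyloxy)methyl}pyrrolidine (10 mol%), CH2Cl2, rt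
Reagents that add atoms: hydrogen peroxide, OO
Why: The same organocatalytic iminium–enamine epoxidation with the enantiomeric (S)-catalyst should set both centers as the trans-(2S,3R) epoxide.

Step 7
Reactants: 11 (2S,3R)-3-[3,4-bis(benzyloxy)phenyl]oxirane-2-carbaldehyde; 6 [3-(benzyloxy)phenoxy]titanium triisopropoxide
Product: 13 (2S,3R)-7-(benzyloxy)-2-[3,4-bis(benzyloxy)phenyl]chromane-3,4-diol (2,3-trans; C4 epimers), via titanium-bound epoxy carbinol 12 (not isolated)
Conditions: 6 (1.1 equiv, CH2Cl2 stock solution), 11, CH2Cl2, −20 °C to rt; aq. potassium sodium tartrate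
Reagents that add atoms: none
Why: Proposed new method: the same titanium-phenolate ortho-hydroxyalkylation (closest known type: ortho-hydroxyalkylation of metal phenolates by aldehydes) followed by titanium-assisted 6-endo-tet opening of the oxirane by the phenolate oxygen (closest known type: distal opening of 2,3-epoxy alcohols under Ti(OiPr)4) should build ring C, with C2 set by inversion at the benzylic oxirane carbon and C3 carried over, giving the 2,3-trans (2S,3R) diol.

Step 8
Reactants: 13 (2S,3R)-7-(benzyloxy)-2-[3,4-bis(benzyloxy)phenyl]chromane-3,4-diol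
Product: 14 (2S,3R)-7-(benzyloxy)-2-[3,4-bis(benzyloxy)phenyl]chroman-3-ol
Conditions: Et3SiH (5 equiv), CF3CO2H (3 equiv), CH2Cl2, −40 °C to 0 °C
Reagents that add atoms: none
Why: Ionic hydrogenation, in which acid ionises the C4 hydroxyl to a cation stabilised by O1 and the para benzyloxy group and the silane reduces it to the methylene; no stereocenter is formed and C2 and C3 are untouched.

Step 9
Reactants: 14 (2S,3R)-7-(benzyloxy)-2-[3,4-bis(benzyloxy)phenyl]chroman-3-ol
Product: 15 (2S)-7-(benzyloxy)-2-[3,4-bis(benzyloxy)phenyl]chroman-3-one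
Conditions: Dess–Martin periodinane (1.5 equiv), wet CH2Cl2, rt; aq. NaHCO3
Reagents that add atoms: none
Why: Dess–Martin oxidation under near-neutral conditions should give the C3 ketone without epimerising the adjacent benzylic C2.

Step 10
Reactants: 15 (2S)-7-(benzyloxy)-2-[3,4-bis(benzyloxy)phenyl]chroman-3-one
Product: 16 (2S,3S)-7-(benzyloxy)-2-[3,4-bis(benzyloxy)phenyl]chroman-3-ol
Conditions: LiBH(s-Bu)3 (1.5 equiv), THF, −78 °C; H2O
Reagents that add atoms: none
Why: Diastereoselective ketone reduction by a bulky hydride, which should attack equatorially and place the new C3 hydroxyl axial and cis to the C2 aryl group, giving the (2S,3S) alcohol.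

Step 11
Reactants: 8 (2R,3S)-7-(benzyloxy)-2-[4-(benzyloxy)phenyl]chromane-3,4-diol; 16 (2S,3S)-7-(benzyloxy)-2-[3,4-bis(benzyloxy)phenyl]chroman-3-ol
Product: 17 penta-O-benzyl-guibourtinidol-(4α→6)-ent-epifisetinidol
Conditions: Yb(OTf)3 (20 mol%), 16 (3 equiv), slow addition of 8, 4 Å MS, CH2Cl2, 0 °C to rt
Reagents that add atoms: none
Why: Lewis-acid catalysed Friedel–Crafts benzylation through the flavan-4-yl cation (stabilised by O1 and the 7-benzyloxy group), which C6 of 16 (para to its ring oxygen, ortho to its benzyloxy group, less hindered than C8) should attack on the face opposite to the C3 hydroxyl, setting C4 as the 3,4-trans (4α) center.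

Step 12
Reactants: 17 penta-O-benzyl-guibourtinidol-(4α→6)-ent-epifisetinidol
Product: 18 guibourtinidol-(4α→6)-ent-epifisetinidol (CNP0243811.1)
Conditions: H2 (1 atm), Pd(OH)2/C, THF/MeOH/H2O, rt
Reagents that add atoms: none
Why: Catalytic hydrogenolysis of the five benzyl ethers under neutral conditions should free the phenols without touching the stereocenters or the ring C–O bonds.

Compound list
1 | 4-(benzyloxy)benzaldehyde | O=Cc1ccc(OCc2ccccc2)cc1 | starting material
2 | (triphenylphosphoranylidene)acetaldehyde | O=CC=P(c1ccccc1)(c1ccccc1)c1ccccc1 | starting material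
3 | (E)-3-[4-(benzyloxy)phenyl]prop-2-enal | O=C/C=C/c1ccc(OCc2ccccc2)cc1 | intermediate
4 | (2R,3S)-3-[4-(benzyloxy)phenyl]oxirane-2-carbaldehyde | O=C[C@@H]1O[C@H]1c1ccc(OCc2ccccc2)cc1 | intermediate
5 | 3-(benzyloxy)phenol | Oc1cccc(OCc2ccccc2)c1 | starting material
6 | [3-(benzyloxy)phenoxy]titanium triisopropoxide | CC(C)O[Ti](OC(C)C)(OC(C)C)Oc1cccc(OCc2ccccc2)c1 | intermediate
7 | [4-(benzyloxy)-2-hydroxyphenyl]{trans-3-[4-(benzyloxy)phenyl]oxiran-2-yl}methanol, oxirane carbons configured as in 4, carbinol epimers, held on titanium in the flask and drawn metal-free | Oc1cc(OCc2ccccc2)ccc1C(O)[C@@H]1O[C@H]1c1ccc(OCc2ccccc2)cc1 | intermediate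
8 | (2R,3S)-7-(benzyloxy)-2-[4-(benzyloxy)phenyl]chromane-3,4-diol, 2,3-trans, C4 epimers | c1ccccc1COc1ccc([C@H]2Oc3cc(OCc4ccccc4)ccc3C(O)[C@@H]2O)cc1 | intermediate
9 | 3,4-bis(benzyloxy)benzaldehyde | O=Cc1ccc(OCc2ccccc2)c(OCc2ccccc2)c1 | starting material
10 | (E)-3-[3,4-bis(benzyloxy)phenyl]prop-2-enal | O=C/C=C/c1ccc(OCc2ccccc2)c(OCc2ccccc2)c1 | intermediate
11 | (2S,3R)-3-[3,4-bis(benzyloxy)phenyl]oxirane-2-carbaldehyde | O=C[C@H]1O[C@@H]1c1ccc(OCc2ccccc2)c(OCc2ccccc2)c1 | intermediate
12 | [4-(benzyloxy)-2-hydroxyphenyl]{trans-3-[3,4-bis(benzyloxy)phenyl]oxiran-2-yl}methanol, oxirane carbons configured as in 11, carbinol epimers, held on titanium in the flask and drawn metal-free | Oc1cc(OCc2ccccc2)ccc1C(O)[C@H]1O[C@@H]1c1ccc(OCc2ccccc2)c(OCc2ccccc2)c1 | intermediate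
13 | (2S,3R)-7-(benzyloxy)-2-[3,4-bis(benzyloxy)phenyl]chromane-3,4-diol, 2,3-trans, C4 epimers | c1ccccc1COc1ccc([C@@H]2Oc3cc(OCc4ccccc4)ccc3C(O)[C@H]2O)cc1OCc5ccccc5 | intermediate
14 | (2S,3R)-7-(benzyloxy)-2-[3,4-bis(benzyloxy)phenyl]chroman-3-ol (tri-O-benzyl-ent-fisetinidol, 2,3-trans) | c1ccccc1COc1ccc([C@@H]2Oc3cc(OCc4ccccc4)ccc3C[C@H]2O)cc1OCc5ccccc5 | intermediate
15 | (2S)-7-(benzyloxy)-2-[3,4-bis(benzyloxy)phenyl]chroman-3-one | c1ccccc1COc1ccc([C@@H]2Oc3cc(OCc4ccccc4)ccc3CC2=O)cc1OCc5ccccc5 | intermediate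
16 | (2S,3S)-7-(benzyloxy)-2-[3,4-bis(benzyloxy)phenyl]chroman-3-ol (tri-O-benzyl-ent-epifisetinidol, 2,3-cis) | c1ccccc1COc1ccc([C@@H]2Oc3cc(OCc4ccccc4)ccc3C[C@@H]2O)cc1OCc5ccccc5 | intermediate
17 | penta-O-benzyl-guibourtinidol-(4α→6)-ent-epifisetinidol: (2R,3S)-7-(benzyloxy)-2-[4-(benzyloxy)phenyl]chroman-3-ol carrying at C4, trans to the 3-hydroxyl (4α), the (2S,3S)-7-(benzyloxy)-2-[3,4-bis(benzyloxy)phenyl]-3-hydroxychroman-6-yl group | c1ccccc1COc1ccc([C@H]2Oc3cc(OCc4ccccc4)ccc3[C@@H](c3cc4c(cc3OCc5ccccc5)O[C@@H](c3ccc(OCc5ccccc5)c(OCc5ccccc5)c3)[C@@H](O)C4)[C@@H]2O)cc1 | intermediate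
18 | guibourtinidol-(4α→6)-ent-epifisetinidol, (2R,3S,4R)-4-[(2S,3S)-2-(3,4-dihydroxyphenyl)-3,7-dihydroxychroman-6-yl]-2-(4-hydroxyphenyl)chromane-3,7-diol | Oc1ccc([C@H]2Oc3cc(O)ccc3[C@@H](c3cc4c(cc3O)O[C@@H](c3ccc(O)c(O)c3)[C@@H](O)C4)[C@@H]2O)cc1 | target

Total steps: 12
Longest linear sequence: 8 steps (steps 5 to 12)

Steps most likely to fail

Step 4 (labelled step). The phenolate may react at its para carbon or add twice to give a diarylmethane. Isopropoxide may reduce the aldehyde by hydride transfer. The oxirane may open in the 5-exo sense or ionise at C2 with loss of configuration. The fallback uses known chemistry, sets out from 1 and comes back at 8. Claisen–Schmidt condensation of 1 with commercial 1-[4-(benzyloxy)-2-hydroxyphenyl]ethanone (KOH, EtOH) should give (E)-1-[4-(benzyloxy)-2-hydroxyphenyl]-3-[4-(benzyloxy)phenyl]prop-2-en-1-one F1. O-Allylation (allyl bromide, K2CO3, DMF) should give (E)-1-[2-(allyloxy)-4-(benzyloxy)phenyl]-3-[4-(benzyloxy)phenyl]prop-2-en-1-one F2. Juliá–Colonna epoxidation (poly-L-leucine, urea–H2O2, DBU, THF) should give [2-(allyloxy)-4-(benzyloxy)phenyl]{(2R,3S)-3-[4-(benzyloxy)phenyl]oxiran-2-yl}methanone F3. NaBH4 in MeOH/THF should reduce it to [2-(allyloxy)-4-(benzyloxy)phenyl]{trans-3-[4-(benzyloxy)phenyl]oxiran-2-yl}methanol F4. Pd(PPh3)4 with morpholine then removes the allyl group under neutral conditions to give the metal-free form of 7, and catalytic camphorsulfonic acid (CH2Cl2, 0 °C) closes ring C by the same 6-endo opening to give 8.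

Step 7 (labelled step). The same processes threaten this step, and the more electron-rich 3,4-bis(benzyloxy)phenyl group makes ionisation at C2, with loss of the trans relationship, more likely. The fallback uses known chemistry, sets out from 9 and comes back at 13. Claisen–Schmidt condensation of 9 with 1-[4-(benzyloxy)-2-hydroxyphenyl]ethanone should give (E)-1-[4-(benzyloxy)-2-hydroxyphenyl]-3-[3,4-bis(benzyloxy)phenyl]prop-2-en-1-one F5. O-Allylation should give (E)-1-[2-(allyloxy)-4-(benzyloxy)phenyl]-3-[3,4-bis(benzyloxy)phenyl]prop-2-en-1-one F6. Juliá–Colonna epoxidation with poly-D-leucine should give [2-(allyloxy)-4-(benzyloxy)phenyl]{(2S,3R)-3-[3,4-bis(benzyloxy)phenyl]oxiran-2-yl}methanone F7. NaBH4 should give [2-(allyloxy)-4-(benzyloxy)phenyl]{trans-3-[3,4-bis(benzyloxy)phenyl]oxiran-2-yl}methanol F8. Deallylation with Pd(PPh3)4 and morpholine gives the metal-free form of 12, which catalytic camphorsulfonic acid cyclises to 13.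

Step 11. Ring A of a second molecule of the electrophile may capture the cation (self-condensation). The nucleophile may attack the face syn to the C3 hydroxyl, and substitution may occur at C8 of the nucleophile. The fallback relies on neighbouring-group control, sets out from 8 and comes back at 17. Acetylation (Ac2O, pyridine, DMAP) should give (2R,3R)-7-(benzyloxy)-2-[4-(benzyloxy)phenyl]chromane-3,4-diyl diacetate F9. With catalytic TMSOTf in CH2Cl2 at −40 °C and excess 16, the 4-acetate leaves and the 3-acetate bridges the cation as an acetoxonium ion, so that C6 of 16 must enter trans to it; this should give the 3-O-acetyl derivative of 17, F10. K2CO3 in MeOH/THF then removes the acetate to give 17. Slow addition of the electrophile to excess nucleophile is kept to hold back self-condensation.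

Further compounds
F1 | step 4 | (E)-1-[4-(benzyloxy)-2-hydroxyphenyl]-3-[4-(benzyloxy)phenyl]prop-2-en-1-one | O=C(/C=C/c1ccc(OCc2ccccc2)cc1)c1ccc(OCc2ccccc2)cc1O
F2 | step 4 | (E)-1-[2-(allyloxy)-4-(benzyloxy)phenyl]-3-[4-(benzyloxy)phenyl]prop-2-en-1-one | C=CCOc1cc(OCc2ccccc2)ccc1C(=O)/C=C/c1ccc(OCc2ccccc2)cc1
F3 | step 4 | [2-(allyloxy)-4-(benzyloxy)phenyl]{(2R,3S)-3-[4-(benzyloxy)phenyl]oxiran-2-yl}methanone | C=CCOc1cc(OCc2ccccc2)ccc1C(=O)[C@@H]1O[C@H]1c1ccc(OCc2ccccc2)cc1
F4 | step 4 | [2-(allyloxy)-4-(benzyloxy)phenyl]{trans-3-[4-(benzyloxy)phenyl]oxiran-2-yl}methanol, oxirane as in F3, carbinol epimers | C=CCOc1cc(OCc2ccccc2)ccc1C(O)[C@@H]1O[C@H]1c1ccc(OCc2ccccc2)cc1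
F5 | step 7 | (E)-1-[4-(benzyloxy)-2-hydroxyphenyl]-3-[3,4-bis(benzyloxy)phenyl]prop-2-en-1-one | O=C(/C=C/c1ccc(OCc2ccccc2)c(OCc2ccccc2)c1)c1ccc(OCc2ccccc2)cc1O
F6 | step 7 | (E)-1-[2-(allyloxy)-4-(benzyloxy)phenyl]-3-[3,4-bis(benzyloxy)phenyl]prop-2-en-1-one | C=CCOc1cc(OCc2ccccc2)ccc1C(=O)/C=C/c1ccc(OCc2ccccc2)c(OCc2ccccc2)c1
F7 | step 7 | [2-(allyloxy)-4-(benzyloxy)phenyl]{(2S,3R)-3-[3,4-bis(benzyloxy)phenyl]oxiran-2-yl}methanone | C=CCOc1cc(OCc2ccccc2)ccc1C(=O)[C@H]1O[C@@H]1c1ccc(OCc2ccccc2)c(OCc2ccccc2)c1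
F8 | step 7 | [2-(allyloxy)-4-(benzyloxy)phenyl]{trans-3-[3,4-bis(benzyloxy)phenyl]oxiran-2-yl}methanol, oxirane as in F7, carbinol epimers | C=CCOc1cc(OCc2ccccc2)ccc1C(O)[C@H]1O[C@@H]1c1ccc(OCc2ccccc2)c(OCc2ccccc2)c1
F9 | step 11 | (2R,3R)-7-(benzyloxy)-2-[4-(benzyloxy)phenyl]chromane-3,4-diyl diacetate, C4 epimers | c1ccccc1COc1ccc([C@H]2Oc3cc(OCc4ccccc4)ccc3C(OC(C)=O)[C@@H]2OC(C)=O)cc1
F10 | step 11 | 3-O-acetyl derivative of 17 (acetate on the upper unit) | c1ccccc1COc1ccc([C@H]2Oc3cc(OCc4ccccc4)ccc3[C@@H](c3cc4c(cc3OCc5ccccc5)O[C@@H](c3ccc(OCc5ccccc5)c(OCc5ccccc5)c3)[C@@H](O)C4)[C@@H]2OC(C)=O)cc1
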